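**Plan**

1. Numbering used here: dienone ring C1 (C=O) to C6, allyl group on C2, fully substituted carbon C4; side chain C7 (CH–CH3) and C8 (CH–O, aryl).
2. Retrosynthesis: the C8 acetate goes back to silyl ether 22. Both ring double bonds C2=C3 and C5=C6 are then cut, which gives the C3–C4–C5 piece 13 (aldehyde and methyl ester on C4) and the C2–C1–C6 piece 17 (allylated acetonyl ylide). 13 goes back to α-methoxy ester 10 (C4–C3 bond), then to vinyl compound 5, then to veratraldehyde and a (Z)-crotyl boronate (C7–C8 bond).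
3. Forward order: side chain (steps 1, 2), vinyl group to methoxy ester (3–5), quaternary C4 (6), ylide (7), six-membered ring from the two three-carbon pieces in one flask (8), silyl-to-acetyl exchange (9).
4. Enabling feature: C4 bears no hydrogen and stands between C3 (aldehyde level) and C5 (ester level, already carrying the methoxy group that the target keeps). C2–C1(=O)–C6 is an acetone unit whose two α-carbons can be made an enolate carbon (C2) and a phosphorus ylide carbon (C6). Aldol at C3 and Wittig reaction at C5 therefore give the cross-conjugated 3-methoxycyclohexa-2,5-dienone directly.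
5. Stereochemistry: C7 and C8 come from the catalyst-controlled syn crotylboration; C4 comes from allylic 1,3-strain control in the enolate formylation; the ring-forming step makes only sp2 carbons.

Key step: step 8

Remark: the carbinol centre made in step 3 is carried as a mixture of epimers through 6–10, because it becomes planar in step 6. cis-Crotylboronic acid pinacol ester, (R)-TRIP and 1-(triphenylphosphoranylidene)propan-2-one are taken as commercial.

**Route**

Step 1
Reactants: 1 3,4-dimethoxybenzaldehyde; 2 (Z)-crotylboronic acid pinacol ester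
Product: 4 (1R,2S)-1-(3,4-dimethoxyphenyl)-2-methylbut-3-en-1-ol, via pinacol borate ester 3 (not isolated)
Conditions: (R)-TRIP [(R)-3,3'-bis(2,4,6-triisopropylphenyl)-1,1'-binaphthalene-2,2'-diyl hydrogen phosphate] (5 mol%), PhMe, −30 °C; then aq. NaHCO3
Reagents that add atoms: none
Why: Chiral phosphoric acid-catalysed crotylboration through a closed chair (Zimmerman–Traxler) transition state; the (Z)-boronate gives the syn adduct and the (R)-catalyst is expected to direct the crotyl group to the Re face of the aldehyde, which sets C1 as R and C2 as S.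

Step 2
Reactants: 4 (1R,2S)-1-(3,4-dimethoxyphenyl)-2-methylbut-3-en-1-ol
Product: 5 tert-butyl{[(1R,2S)-1-(3,4-dimethoxyphenyl)-2-methylbut-3-en-1-yl]oxy}dimethylsilane
Conditions: TBSOTf, 2,6-lutidine, CH2Cl2, 0 °C
Reagents that add atoms: tert-butyldimethylsilyl trifluoromethanesulfonate, CC(C)(C)[Si](C)(C)OS(=O)(=O)C(F)(F)F
Why: Silylation of a hindered benzylic secondary alcohol with the silyl triflate; the ether should withstand the oxidants, amide bases and heating of steps 3 to 8.

Step 3
Reactants: 5 tert-butyl{[(1R,2S)-1-(3,4-dimethoxyphenyl)-2-methylbut-3-en-1-yl]oxy}dimethylsilane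
Product: 6 (3S,4R)-4-[(tert-butyldimethylsilyl)oxy]-4-(3,4-dimethoxyphenyl)-3-methylbutane-1,2-diol (both C2 epimers)
Conditions: OsO4 (2 mol%), N-methylmorpholine N-oxide, acetone/H2O, rt
Reagents that add atoms: N-methylmorpholine N-oxide, C[N+]1([O-])CCOCC1; water, O
Why: OsO4-catalysed syn dihydroxylation of the terminal alkene with the N-oxide as reoxidant; the new carbinol centre need not be controlled because it is planarised in step 6.

Step 4
Reactants: 6 (3S,4R)-4-[(tert-butyldimethylsilyl)oxy]-4-(3,4-dimethoxyphenyl)-3-methylbutane-1,2-diol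
Product: 8 (3S,4R)-4-[(tert-butyldimethylsilyl)oxy]-4-(3,4-dimethoxyphenyl)-2-hydroxy-3-methylbutanoic acid (both C2 epimers), via hydroxy aldehyde 7 (not isolated)
Conditions: TEMPO (10 mol%), NaOCl (5 mol%), NaClO2, MeCN/aq. phosphate buffer (pH 6.7), 35 °C
Reagents that add atoms: sodium chlorite, [Na+].[O-]Cl=O
Why: TEMPO-catalysed chlorite oxidation takes the primary alcohol through aldehyde 7 to the acid and should leave the secondary hydroxyl, the silyl ether and the electron-rich arene untouched, since hypochlorite is present only in catalytic amount.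

Step 5
Reactants: 8 (3S,4R)-4-[(tert-butyldimethylsilyl)oxy]-4-(3,4-dimethoxyphenyl)-2-hydroxy-3-methylbutanoic acid
Product: 10 methyl (3S,4R)-4-[(tert-butyldimethylsilyl)oxy]-4-(3,4-dimethoxyphenyl)-2-methoxy-3-methylbutanoate (both C2 epimers), via hydroxy methyl ester 9 (not isolated)
Conditions: MeI (excess), Ag2O, MeCN, 40 °C, dark
Reagents that add atoms: iodomethane, CI
Why: Purdie methylation; the silver carboxylate is esterified first and the α-hydroxyl is then etherified under neutral conditions, so that enolate formation and C-methylation are avoided.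

Step 6
Reactants: 10 methyl (3S,4R)-4-[(tert-butyldimethylsilyl)oxy]-4-(3,4-dimethoxyphenyl)-2-methoxy-3-methylbutanoate
Product: 13 methyl (2S,3R,4R)-4-[(tert-butyldimethylsilyl)oxy]-4-(3,4-dimethoxyphenyl)-2-formyl-2-methoxy-3-methylbutanoate, via lithium enolate 11 (not isolated), via lithium hemiacetalate 12 (not isolated)
Conditions: LiN(iPr)2, THF, −78 °C; HCO2Me (excess), −78 °C; AcOH, −78 °C to rt
Reagents that add atoms: methyl formate, COC=O
Why: Claisen-type C-formylation of an ester enolate; the enolate should adopt the conformation in which the C3–H bond eclipses the enolate plane (allylic 1,3-strain), so methyl formate enters anti to the bulky CH(OTBS)Ar group and sets the quaternary centre as 2S, and acidification at −78 °C lets adduct 12 collapse to the non-enolisable aldehyde.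

Step 7
Reactants: 14 1-(triphenylphosphoranylidene)propan-2-one; 15 allyl bromide
Product: 17 1-(triphenylphosphoranylidene)hex-5-en-2-one, via lithium ylide anion 16 (not isolated)
Conditions: LiN(iPr)2, THF, −78 °C; then 15, −78 °C to rt
Reagents that add atoms: none
Why: γ-Alkylation of an acyl ylide through its ylide anion, which reacts with alkyl halides at the enolate carbon and not at the ylide carbon.

Step 8
Reactants: 17 1-(triphenylphosphoranylidene)hex-5-en-2-one; 13 methyl (2S,3R,4R)-4-[(tert-butyldimethylsilyl)oxy]-4-(3,4-dimethoxyphenyl)-2-formyl-2-methoxy-3-methylbutanoate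
Product: 22 (4R)-4-{(1R,2R)-1-[(tert-butyldimethylsilyl)oxy]-1-(3,4-dimethoxyphenyl)propan-2-yl}-4,5-dimethoxy-2-(prop-2-en-1-yl)cyclohexa-2,5-dien-1-one, via lithium ylide anion 18 (not isolated), via aldol adduct 19 (not isolated), via hydroxy enone 20 (not isolated), via mesylate 21 (not isolated)
Conditions: 17, LiN(iPr)2, THF, −78 °C; add 13, −78 °C; AcOH, −78 °C; exchange THF for PhMe, 110 °C; then MsCl, Et3N, 0 °C; DBU, 0 °C to rt
Reagents that add atoms: none
Why: Proposed new method: LiN(iPr)2 removes the C2 proton of keto ylide 17 and the ylide anion 18 adds through its enolate carbon C2 to the non-enolisable aldehyde carbon C3 of 13 (aldol, first bond) while the stabilised ylide carbon C6 stays untouched; after a cold AcOH quench, heating lets C6 attack the ester carbonyl C5 and the oxaphosphetane loses Ph3PO with the methoxy group kept on C5 (second bond, now C5=C6), and mesylation with E1cB loss of the C3 oxygen then makes C2=C3. The closest known reaction types are the γ-aldol reactions of lithiated acyl ylides, the aldol or Michael additions of 4-(triphenylphosphoranylidene)acetoacetates that end in an intramolecular Wittig ring closure, and the intramolecular Wittig olefination of ester carbonyls by stabilised ylides (tetronates from Ph3P=C=C=O and α-hydroxy esters); their union in one annulation on a formyl ester is new. The six-membered carbocycle is closed by the intramolecular Wittig reaction (6-exo attack on the ester C=O), helped by the fully substituted C4 (Thorpe–Ingold effect) and the inductive pull of its methoxy group. No stereocentre is made that survives (C2 and C3 end as sp2 carbons and the ring fixes the C2=C3 geometry), and C4 and the two side-chain centres carry no acidic hydrogen. The step needs site selectivity (enolate carbon against ylide carbon, aldehyde against ester) and the right order of events: the enolate end and the aldehyde are by far the most reactive pair at −78 °C, the ester can be reached only intramolecularly, and elimination is held back until the ring exists because a premature acyclic enone would have the wrong geometry for closure. The cold quench is needed because the lithium aldolate could otherwise fragment with transfer of the formyl carbon.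

Step 9
Reactants: 22 (4R)-4-{(1R,2R)-1-[(tert-butyldimethylsilyl)oxy]-1-(3,4-dimethoxyphenyl)propan-2-yl}-4,5-dimethoxy-2-(prop-2-en-1-yl)cyclohexa-2,5-dien-1-one
Product: 24 (1R,2R)-1-(3,4-dimethoxyphenyl)-2-[(1R)-1,2-dimethoxy-4-oxo-5-(prop-2-en-1-yl)cyclohexa-2,5-dien-1-yl]propyl acetate, via benzylic alcohol 23 (not isolated)
Conditions: HF·pyridine, pyridine, THF, 0 °C; then Ac2O, DMAP, 0 °C to rt
Reagents that add atoms: acetic anhydride, CC(=O)OC(C)=O
Why: Fluoride cleavage of the silyl ether in a buffered, weakly acidic medium followed at once by DMAP-catalysed acetylation in the same flask, so that the free alcohol 23 should have little time to add to the vinylogous ester carbon C5; no stereocentre is touched.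

**Compound list**

1 | 3,4-dimethoxybenzaldehyde (veratraldehyde) | COc1ccc(C=O)cc1OC | starting material
2 | (Z)-crotylboronic acid pinacol ester | C/C=C\CB1OC(C)(C)C(C)(C)O1 | starting material
3 | 2-{[(1R,2S)-1-(3,4-dimethoxyphenyl)-2-methylbut-3-en-1-yl]oxy}-4,4,5,5-tetramethyl-1,3,2-dioxaborolane | C=C[C@H](C)[C@@H](OB1OC(C)(C)C(C)(C)O1)c1ccc(OC)c(OC)c1 | intermediate
4 | (1R,2S)-1-(3,4-dimethoxyphenyl)-2-methylbut-3-en-1-ol | C=C[C@H](C)[C@@H](O)c1ccc(OC)c(OC)c1 | intermediate
5 | tert-butyl{[(1R,2S)-1-(3,4-dimethoxyphenyl)-2-methylbut-3-en-1-yl]oxy}dimethylsilane | C=C[C@H](C)[C@@H](O[Si](C)(C)C(C)(C)C)c1ccc(OC)c(OC)c1 | intermediate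
6 | (3S,4R)-4-[(tert-butyldimethylsilyl)oxy]-4-(3,4-dimethoxyphenyl)-3-methylbutane-1,2-diol, both C2 epimers | OCC(O)[C@H](C)[C@@H](O[Si](C)(C)C(C)(C)C)c1ccc(OC)c(OC)c1 | intermediate
7 | (3S,4R)-4-[(tert-butyldimethylsilyl)oxy]-4-(3,4-dimethoxyphenyl)-2-hydroxy-3-methylbutanal, both C2 epimers | O=CC(O)[C@H](C)[C@@H](O[Si](C)(C)C(C)(C)C)c1ccc(OC)c(OC)c1 | intermediate
8 | (3S,4R)-4-[(tert-butyldimethylsilyl)oxy]-4-(3,4-dimethoxyphenyl)-2-hydroxy-3-methylbutanoic acid, both C2 epimers | OC(=O)C(O)[C@H](C)[C@@H](O[Si](C)(C)C(C)(C)C)c1ccc(OC)c(OC)c1 | intermediate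
9 | methyl (3S,4R)-4-[(tert-butyldimethylsilyl)oxy]-4-(3,4-dimethoxyphenyl)-2-hydroxy-3-methylbutanoate, both C2 epimers | COC(=O)C(O)[C@H](C)[C@@H](O[Si](C)(C)C(C)(C)C)c1ccc(OC)c(OC)c1 | intermediate
10 | methyl (3S,4R)-4-[(tert-butyldimethylsilyl)oxy]-4-(3,4-dimethoxyphenyl)-2-methoxy-3-methylbutanoate, both C2 epimers | COC(=O)C(OC)[C@H](C)[C@@H](O[Si](C)(C)C(C)(C)C)c1ccc(OC)c(OC)c1 | intermediate
11 | lithium enolate of 10 | COC(O[Li])=C(OC)[C@H](C)[C@@H](O[Si](C)(C)C(C)(C)C)c1ccc(OC)c(OC)c1 | intermediate
12 | lithium hemiacetalate formed from 11 and methyl formate (tetrahedral adduct at the new formyl carbon) | COC(=O)[C@@](OC)(C(OC)O[Li])[C@H](C)[C@@H](O[Si](C)(C)C(C)(C)C)c1ccc(OC)c(OC)c1 | intermediate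
13 | methyl (2S,3R,4R)-4-[(tert-butyldimethylsilyl)oxy]-4-(3,4-dimethoxyphenyl)-2-formyl-2-methoxy-3-methylbutanoate | COC(=O)[C@@](OC)(C=O)[C@H](C)[C@@H](O[Si](C)(C)C(C)(C)C)c1ccc(OC)c(OC)c1 | intermediate
14 | 1-(triphenylphosphoranylidene)propan-2-one | CC(=O)C=P(c1ccccc1)(c1ccccc1)c1ccccc1 | starting material
15 | allyl bromide | C=CCBr | starting material
16 | lithium ylide anion of 14 (lithium enolate at the methyl carbon) | C=C(O[Li])C=P(c1ccccc1)(c1ccccc1)c1ccccc1 | intermediate
17 | 1-(triphenylphosphoranylidene)hex-5-en-2-one | C=CCCC(=O)C=P(c1ccccc1)(c1ccccc1)c1ccccc1 | intermediate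
18 | lithium ylide anion of 17 (lithium enolate at C3 of the hexenone) | C=CCC=C(O[Li])C=P(c1ccccc1)(c1ccccc1)c1ccccc1 | intermediate
19 | methyl (2S)-2-{(1R,2R)-1-[(tert-butyldimethylsilyl)oxy]-1-(3,4-dimethoxyphenyl)propan-2-yl}-3-hydroxy-2-methoxy-5-oxo-4-(prop-2-en-1-yl)-6-(triphenylphosphoranylidene)hexanoate, epimers at C3 and C4 | C=CCC(C(=O)C=P(c1ccccc1)(c1ccccc1)c1ccccc1)C(O)[C@](OC)(C(=O)OC)[C@H](C)[C@@H](O[Si](C)(C)C(C)(C)C)c1ccc(OC)c(OC)c1 | intermediate
20 | (4S)-4-{(1R,2R)-1-[(tert-butyldimethylsilyl)oxy]-1-(3,4-dimethoxyphenyl)propan-2-yl}-5-hydroxy-3,4-dimethoxy-6-(prop-2-en-1-yl)cyclohex-2-en-1-one, epimers at C5 and C6 | C=CCC1C(O)[C@@](OC)([C@H](C)[C@@H](O[Si](C)(C)C(C)(C)C)c2ccc(OC)c(OC)c2)C(OC)=CC1=O | intermediate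
21 | methanesulfonate of the C5 hydroxyl of 20 | C=CCC1C(OS(C)(=O)=O)[C@@](OC)([C@H](C)[C@@H](O[Si](C)(C)C(C)(C)C)c2ccc(OC)c(OC)c2)C(OC)=CC1=O | intermediate
22 | (4R)-4-{(1R,2R)-1-[(tert-butyldimethylsilyl)oxy]-1-(3,4-dimethoxyphenyl)propan-2-yl}-4,5-dimethoxy-2-(prop-2-en-1-yl)cyclohexa-2,5-dien-1-one | C=CCC1=C[C@@](OC)([C@H](C)[C@@H](O[Si](C)(C)C(C)(C)C)c2ccc(OC)c(OC)c2)C(OC)=CC1=O | intermediate
23 | (4R)-4-[(1R,2R)-1-(3,4-dimethoxyphenyl)-1-hydroxypropan-2-yl]-4,5-dimethoxy-2-(prop-2-en-1-yl)cyclohexa-2,5-dien-1-one | C=CCC1=C[C@@](OC)([C@H](C)[C@@H](O)c2ccc(OC)c(OC)c2)C(OC)=CC1=O | intermediate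
24 | (1R,2R)-1-(3,4-dimethoxyphenyl)-2-[(1R)-1,2-dimethoxy-4-oxo-5-(prop-2-en-1-yl)cyclohexa-2,5-dien-1-yl]propyl acetate | C=CCC1=C[C@@](OC)([C@H](C)[C@@H](OC(C)=O)c2ccc(OC)c(OC)c2)C(OC)=CC1=O | target

**Step count and risks**

Total step count: 9. Longest linear sequence: 8 (steps 1–6, 8, 9).

Step 8 (proposed new method). The stabilised ylide may attack the hindered ester carbonyl too slowly, so that on long heating the aldol adduct reverts or fragments before the ring closes. Fallback with known reactions, setting out from 13 and coming back at 22: the aldol of 13 with 18 is run as above and adduct 19 is isolated. Zn in AcOH removes the phosphorus reductively to give the methyl ketone aldol F1, and TESOTf/2,6-lutidine gives its triethylsilyl ether F2. LiN(SiMe3)2 in THF (−78 to 0 °C) then closes the ring by intramolecular Claisen condensation of the methyl ketone enolate onto the ester, giving the cyclic 1,3-dione F3. Catalytic TsOH in PhMe eliminates triethylsilanol to the 5-hydroxy dienone F4, and TMSCHN2 in MeOH/PhMe O-methylates it. The C5 methyl enol ether is 22; its regioisomer would be separated and returned to F4 by mild acid hydrolysis.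

Step 6. The formyl group may be lost again by retro-Claisen cleavage if adduct 12 collapses while alkoxide is still present, and facial selectivity at the new quaternary centre may be incomplete. Fallback, setting out from 10 and coming back at 13: the enolate 11 is trapped with monomeric formaldehyde (from cracked paraformaldehyde, −78 °C) in an irreversible aldol addition to give the hydroxymethyl ester F5, which is formed under the same facial control and can be purified at the alcohol stage. Dess–Martin periodinane (NaHCO3, CH2Cl2) then gives 13.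

Step 9. Once the silyl group is off, the free benzylic hydroxyl may add to the vinylogous ester carbon C5 and expel methanol (closure to a dihydrobenzofuranone) before it is acetylated. Fallback, setting out from 22 and ending at 24: acylative cleavage of the silyl ether with Ac2O and catalytic Cu(OTf)2 in CH2Cl2 at 0 °C. The silyl ether oxygen is acylated directly and the silyl group leaves as its acetate, so alcohol 23 is never set free; this fallback makes no new compound (F0).

**Further compounds**

F1 | step 8 | methyl (2S)-2-{(1R,2R)-1-[(tert-butyldimethylsilyl)oxy]-1-(3,4-dimethoxyphenyl)propan-2-yl}-3-hydroxy-2-methoxy-5-oxo-4-(prop-2-en-1-yl)hexanoate | C=CCC(C(C)=O)C(O)[C@](OC)(C(=O)OC)[C@H](C)[C@@H](O[Si](C)(C)C(C)(C)C)c1ccc(OC)c(OC)c1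
F2 | step 8 | methyl (2S)-2-{(1R,2R)-1-[(tert-butyldimethylsilyl)oxy]-1-(3,4-dimethoxyphenyl)propan-2-yl}-2-methoxy-5-oxo-4-(prop-2-en-1-yl)-3-[(triethylsilyl)oxy]hexanoate | C=CCC(C(C)=O)C(O[Si](CC)(CC)CC)[C@](OC)(C(=O)OC)[C@H](C)[C@@H](O[Si](C)(C)C(C)(C)C)c1ccc(OC)c(OC)c1
F3 | step 8 | (4S)-4-{(1R,2R)-1-[(tert-butyldimethylsilyl)oxy]-1-(3,4-dimethoxyphenyl)propan-2-yl}-4-methoxy-6-(prop-2-en-1-yl)-5-[(triethylsilyl)oxy]cyclohexane-1,3-dione | C=CCC1C(O[Si](CC)(CC)CC)[C@@](OC)([C@H](C)[C@@H](O[Si](C)(C)C(C)(C)C)c2ccc(OC)c(OC)c2)C(=O)CC1=O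
F4 | step 8 | (4R)-4-{(1R,2R)-1-[(tert-butyldimethylsilyl)oxy]-1-(3,4-dimethoxyphenyl)propan-2-yl}-5-hydroxy-4-methoxy-2-(prop-2-en-1-yl)cyclohexa-2,5-dien-1-one | C=CCC1=C[C@@](OC)([C@H](C)[C@@H](O[Si](C)(C)C(C)(C)C)c2ccc(OC)c(OC)c2)C(O)=CC1=O
F5 | step 6 | methyl (2S,3R,4R)-4-[(tert-butyldimethylsilyl)oxy]-4-(3,4-dimethoxyphenyl)-2-(hydroxymethyl)-2-methoxy-3-methylbutanoate | COC(=O)[C@@](OC)(CO)[C@H](C)[C@@H](O[Si](C)(C)C(C)(C)C)c1ccc(OC)c(OC)c1
F0 | step 9 | none | none
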